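**Plan**
Cuts: the final operations only free O5 (methyl ether) and O3' (benzyl ether) and place the hydroxyl on C3. The target therefore goes back to a 3'-benzyloxy-5,6,7,8,4',5'-hexamethoxyflavone, whose ring C is opened at O1–C2 to an ortho-hydroxyaryl ynone.
Key cut: C8a–O1 and C4a–C4 together. C8a (oxygen-bearing) and C4a (acyl-bearing) are neighbours on ring A and lie between the oxygenated carbons C8 and C5. This is the pattern obtained when the O and the C(=O) of a carboxylic acid add across the triple bond of the symmetric 3,4,5,6-tetramethoxybenzyne.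
Forward order: ring A is bought and raised to the tetramethoxy silylaryl triflate (steps 1–5), and ring B is bought and extended to the arylpropiolic acid (steps 6–8). The halves are joined in step 9, ring C closes in step 10 by 6-endo-dig attack of O1 on C2, the C3 hydroxyl follows in step 11, and both phenols are freed in step 12.
Stereochemistry: the target has no stereocentre and no configured double bond, so none has to be set.

Key step: step 9

**Route**

Step 1
Reactants: 1 2,3,4-trimethoxybenzaldehyde
Product: 3 2,3,4-trimethoxyphenol, via 2,3,4-trimethoxyphenyl formate 2 (not isolated)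
Conditions: 30% H2O2, cat. H2SO4, MeOH, rt
Reagents that add atoms: hydrogen peroxide, OO
Why: Acid-catalysed Dakin oxidation, in which the electron-rich aryl group migrates from carbon to oxygen (Baeyer–Villiger-type shift) and formate 2 is methanolysed in the same flask.

Step 2
Reactants: 3 2,3,4-trimethoxyphenol
Product: 4 1,2,3,4-tetramethoxybenzene
Conditions: MeI, K2CO3, acetone, reflux
Reagents that add atoms: iodomethane, CI
Why: Williamson ether synthesis on the only nucleophilic site of 3.

Step 3
Reactants: 4 1,2,3,4-tetramethoxybenzene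
Product: 7 2,3,4,5-tetramethoxyphenol, via aryllithium 5 (not isolated), via lithium aryltrimethoxyborate 6 (not isolated)
Conditions: n-BuLi, TMEDA, THF, 0 °C; B(OMe)3, −78 °C → rt; AcOH, 30% H2O2, 0 °C → rt
Reagents that add atoms: hydrogen peroxide, OO; in intermediates 5 and 6 only: n-butyllithium, [Li]CCCC, and trimethyl borate, COB(OC)OC
Why: Directed ortho-metalation beside a terminal methoxy group (the two free ring positions of 4 are equivalent), borylation and oxidative 1,2-shift of the aryl group from boron to oxygen form a standard one-flask arene hydroxylation.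

Step 4
Reactants: 7 2,3,4,5-tetramethoxyphenol
Product: 8 2-bromo-3,4,5,6-tetramethoxyphenol
Conditions: NBS (1.0 equiv), CH2Cl2, −20 °C, dark
Reagents that add atoms: N-bromosuccinimide, O=C1CCC(=O)N1Br
Why: Electrophilic aromatic bromination can only strike the one unsubstituted ring carbon, which is ortho to the hydroxyl group, and one equivalent of NBS in a dry solvent at low temperature should hold back oxidation of the electron-rich phenol.

Step 5
Reactants: 8 2-bromo-3,4,5,6-tetramethoxyphenol
Product: 11 2,3,4,5-tetramethoxy-6-(trimethylsilyl)phenyl trifluoromethanesulfonate, via silyl ether 9 (not isolated), via lithium silylphenoxide 10 (not isolated)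
Conditions: HN(SiMe3)2, THF, reflux, then evaporation; n-BuLi, THF, −78 °C; Tf2O, −78 °C → rt
Reagents that add atoms: hexamethyldisilazane, C[Si](C)(C)N[Si](C)(C)C; trifluoromethanesulfonic anhydride, O=S(=O)(OS(=O)(=O)C(F)(F)F)C(F)(F)F; in intermediate 10 only: n-butyllithium, [Li]CCCC
Why: This is the standard entry to ortho-silylaryl triflates, namely O-silylation, bromine–lithium exchange, 1,3 oxygen-to-carbon silyl shift (retro-Brook rearrangement) and O-triflation of the phenoxide, and it is known to tolerate a methoxy group next to the silicon.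

Step 6
Reactants: 12 3-hydroxy-4,5-dimethoxybenzaldehyde
Product: 13 3-(benzyloxy)-4,5-dimethoxybenzaldehyde
Conditions: BnBr, K2CO3, DMF, rt
Reagents that add atoms: benzyl bromide, BrCc1ccccc1
Why: Williamson etherification of the only acidic site gives a benzyl ether that should tolerate n-BuLi at −78 °C, fluoride, carbonate and lithium amide, and that falls to BCl3 together with the 5-methyl ether at the end.

Step 7
Reactants: 13 3-(benzyloxy)-4,5-dimethoxybenzaldehyde
Product: 14 1-(benzyloxy)-5-(2,2-dibromoethenyl)-2,3-dimethoxybenzene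
Conditions: CBr4, PPh3, CH2Cl2, 0 °C
Reagents that add atoms: carbon tetrabromide, BrC(Br)(Br)Br
Why: First stage of the Corey–Fuchs sequence, a Wittig-type olefination of the aldehyde by the dibromomethylene ylide formed in the flask from CBr4 and PPh3.

Step 8
Reactants: 14 1-(benzyloxy)-5-(2,2-dibromoethenyl)-2,3-dimethoxybenzene
Product: 17 3-[3-(benzyloxy)-4,5-dimethoxyphenyl]propiolic acid, via lithium acetylide 15 (not isolated), via lithium arylpropiolate 16 (not isolated)
Conditions: n-BuLi (2.2 equiv), THF, −78 °C; CO2, −78 °C → rt; 1 M HCl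
Reagents that add atoms: carbon dioxide, O=C=O; in intermediates 15 and 16 only: n-butyllithium, [Li]CCCC
Why: Second stage of the Corey–Fuchs sequence, in which two equivalents of n-BuLi convert the dibromoalkene by elimination and bromine–lithium exchange into acetylide 15, whose carboxylation with CO2 is a standard route to arylpropiolic acids.

Step 9
Reactants: 17 3-[3-(benzyloxy)-4,5-dimethoxyphenyl]propiolic acid; 11 2,3,4,5-tetramethoxy-6-(trimethylsilyl)phenyl trifluoromethanesulfonate
Product: 21 3-[3-(benzyloxy)-4,5-dimethoxyphenyl]-1-(2-hydroxy-3,4,5,6-tetramethoxyphenyl)prop-2-yn-1-one, via potassium arylpropiolate 18 (not isolated), via 3,4,5,6-tetramethoxybenzyne 19 (not isolated), via potassium phenoxide of the ynone 20 (not isolated)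
Conditions: 17 (1.3 equiv), KH (1.3 equiv), THF, 0 °C; 11 (1.0 equiv, slow addition), KF, 18-crown-6, THF, 0 °C → rt; AcOH, −20 °C
Reagents that add atoms: potassium hydride, [H-].[K+] (only the potassium of 18 and 20; product 21 holds atoms of 11 and 17 alone)
Why: Fluoride removes the silyl group of 11 and triflate departs, giving aryne 19, whose strained triple bond is attacked by the carboxylate oxygen of 18 (C8a–O1 bond). The resulting ortho-acyloxy aryl anion turns back on its own ester carbonyl through a four-centre transition state and the strained alkoxide collapses with C–O cleavage, so the alkynoyl group ends on carbon (C4a–C4 bond) and phenoxide 20 is released; this is the known formal insertion of arynes into the C–O bond of carboxylic acids, an anionic Fries-type acyl shift. No ring of the target closes and no stereocentre is formed. Regiochemistry is not an issue, because the mirror plane of 19 exchanges the two aryne carbons, each of which has a methoxy neighbour, so a single adduct is possible. The selectivity that matters is acyl transfer over protonation of the aryl anion, which is secured by the preformed potassium salt in aprotic THF, while the Z geometry of the aryl ester holds the alkyne away from the anion and disfavours conjugate attack. Phenoxide 20 should not go on to the pyranone here, since attack on the alkyne would give an unstabilised C3 vinyl anion with no proton donor to trap it, and the cold AcOH quench should deliver the hydrogen-bonded phenol 21.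

Step 10
Reactants: 21 3-[3-(benzyloxy)-4,5-dimethoxyphenyl]-1-(2-hydroxy-3,4,5,6-tetramethoxyphenyl)prop-2-yn-1-one
Product: 22 2-[3-(benzyloxy)-4,5-dimethoxyphenyl]-5,6,7,8-tetramethoxy-4H-chromen-4-one
Conditions: K2CO3, acetone, reflux
Reagents that add atoms: none
Why: Base-mediated intramolecular oxa-Michael addition in the 6-endo-dig mode, now possible because unreacted phenol 21 and hydrogencarbonate protonate C3 after O1 has attacked C2, and K2CO3 in an aprotic solvent is the known setting that favours the flavone over 5-exo-dig closure.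

Step 11
Reactants: 22 2-[3-(benzyloxy)-4,5-dimethoxyphenyl]-5,6,7,8-tetramethoxy-4H-chromen-4-one
Product: 25 2-[3-(benzyloxy)-4,5-dimethoxyphenyl]-3-hydroxy-5,6,7,8-tetramethoxy-4H-chromen-4-one, via 3-lithioflavone 23 (not isolated), via lithium flavon-3-yltrimethoxyborate 24 (not isolated)
Conditions: LiN(i-Pr)2 (LDA), THF, −78 °C; B(OMe)3, −78 °C → 0 °C; AcOH, 30% H2O2, 0 °C → rt
Reagents that add atoms: hydrogen peroxide, OO; in intermediates 23 and 24 only: lithium diisopropylamide, [Li]N(C(C)C)C(C)C, and trimethyl borate, COB(OC)OC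
Why: Flavones are known to be lithiated by LDA at C3, the vinylic position beside the coordinating C4 carbonyl, and borylation followed by peroxide oxidation (1,2-shift from boron to oxygen) turns the anion into the flavonol, while ring A offers no C–H bond and ring B and the benzyl ether should not be touched by the amide base at −78 °C.

Step 12
Reactants: 25 2-[3-(benzyloxy)-4,5-dimethoxyphenyl]-3-hydroxy-5,6,7,8-tetramethoxy-4H-chromen-4-one
Product: 26 3-demethyldigicitrin, 3,5-dihydroxy-2-(3-hydroxy-4,5-dimethoxyphenyl)-6,7,8-trimethoxy-4H-chromen-4-one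
Conditions: BCl3, pentamethylbenzene, CH2Cl2, −78 °C → 0 °C; then H2O
Reagents that add atoms: none
Why: Lewis acid ether cleavage, in which BCl3 held by the C4 carbonyl dealkylates the peri 5-methoxy group through a six-membered chelate and also ionises the aryl benzyl ether, whose cation is taken up by pentamethylbenzene in a Friedel–Crafts reaction, whereas the remaining methoxy groups have no carbonyl partner and should persist at or below 0 °C.

**Compound list**
1 | 2,3,4-trimethoxybenzaldehyde | COc1ccc(C=O)c(OC)c1OC | starting material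
2 | 2,3,4-trimethoxyphenyl formate | COc1ccc(OC=O)c(OC)c1OC | intermediate
3 | 2,3,4-trimethoxyphenol | COc1ccc(O)c(OC)c1OC | intermediate
4 | 1,2,3,4-tetramethoxybenzene | COc1ccc(OC)c(OC)c1OC | intermediate
5 | (2,3,4,5-tetramethoxyphenyl)lithium | [Li]c1cc(OC)c(OC)c(OC)c1OC | intermediate
6 | lithium trimethoxy(2,3,4,5-tetramethoxyphenyl)borate | [Li+].CO[B-](OC)(OC)c1cc(OC)c(OC)c(OC)c1OC | intermediate
7 | 2,3,4,5-tetramethoxyphenol | COc1cc(O)c(OC)c(OC)c1OC | intermediate
8 | 2-bromo-3,4,5,6-tetramethoxyphenol | COc1c(Br)c(O)c(OC)c(OC)c1OC | intermediate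
9 | (2-bromo-3,4,5,6-tetramethoxyphenoxy)trimethylsilane | COc1c(Br)c(O[Si](C)(C)C)c(OC)c(OC)c1OC | intermediate
10 | lithium 2,3,4,5-tetramethoxy-6-(trimethylsilyl)phenoxide | [Li+].COc1c([Si](C)(C)C)c([O-])c(OC)c(OC)c1OC | intermediate
11 | 2,3,4,5-tetramethoxy-6-(trimethylsilyl)phenyl trifluoromethanesulfonate | COc1c(OC)c(OC)c(OC)c(OS(=O)(=O)C(F)(F)F)c1[Si](C)(C)C | intermediate
12 | 3-hydroxy-4,5-dimethoxybenzaldehyde | COc1cc(C=O)cc(O)c1OC | starting material
13 | 3-(benzyloxy)-4,5-dimethoxybenzaldehyde | COc1cc(C=O)cc(OCc2ccccc2)c1OC | intermediate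
14 | 1-(benzyloxy)-5-(2,2-dibromoethenyl)-2,3-dimethoxybenzene | COc1cc(C=C(Br)Br)cc(OCc2ccccc2)c1OC | intermediate
15 | lithium [3-(benzyloxy)-4,5-dimethoxyphenyl]acetylide | [Li]C#Cc1cc(OC)c(OC)c(OCc2ccccc2)c1 | intermediate
16 | lithium 3-[3-(benzyloxy)-4,5-dimethoxyphenyl]propiolate | [Li+].[O-]C(=O)C#Cc1cc(OC)c(OC)c(OCc2ccccc2)c1 | intermediate
17 | 3-[3-(benzyloxy)-4,5-dimethoxyphenyl]propiolic acid | OC(=O)C#Cc1cc(OC)c(OC)c(OCc2ccccc2)c1 | intermediate
18 | potassium 3-[3-(benzyloxy)-4,5-dimethoxyphenyl]propiolate | [K+].[O-]C(=O)C#Cc1cc(OC)c(OC)c(OCc2ccccc2)c1 | intermediate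
19 | 3,4,5,6-tetramethoxybenzyne (1,2-didehydro-3,4,5,6-tetramethoxybenzene) | COC1=C(OC)C(OC)=C(OC)C#C1 | intermediate
20 | potassium 2-{3-[3-(benzyloxy)-4,5-dimethoxyphenyl]prop-2-ynoyl}-3,4,5,6-tetramethoxyphenoxide | [K+].COc1c([O-])c(C(=O)C#Cc2cc(OC)c(OC)c(OCc3ccccc3)c2)c(OC)c(OC)c1OC | intermediate
21 | 3-[3-(benzyloxy)-4,5-dimethoxyphenyl]-1-(2-hydroxy-3,4,5,6-tetramethoxyphenyl)prop-2-yn-1-one | COc1c(O)c(C(=O)C#Cc2cc(OC)c(OC)c(OCc3ccccc3)c2)c(OC)c(OC)c1OC | intermediate
22 | 2-[3-(benzyloxy)-4,5-dimethoxyphenyl]-5,6,7,8-tetramethoxy-4H-chromen-4-one | COc1cc(-c2cc(=O)c3c(OC)c(OC)c(OC)c(OC)c3o2)cc(OCc2ccccc2)c1OC | intermediate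
23 | 2-[3-(benzyloxy)-4,5-dimethoxyphenyl]-3-lithio-5,6,7,8-tetramethoxy-4H-chromen-4-one | COc1cc(-c2oc3c(OC)c(OC)c(OC)c(OC)c3c(=O)c2[Li])cc(OCc2ccccc2)c1OC | intermediate
24 | lithium {2-[3-(benzyloxy)-4,5-dimethoxyphenyl]-5,6,7,8-tetramethoxy-4-oxo-4H-chromen-3-yl}trimethoxyborate | [Li+].COc1cc(-c2oc3c(OC)c(OC)c(OC)c(OC)c3c(=O)c2[B-](OC)(OC)OC)cc(OCc2ccccc2)c1OC | intermediate
25 | 2-[3-(benzyloxy)-4,5-dimethoxyphenyl]-3-hydroxy-5,6,7,8-tetramethoxy-4H-chromen-4-one | COc1cc(-c2oc3c(OC)c(OC)c(OC)c(OC)c3c(=O)c2O)cc(OCc2ccccc2)c1OC | intermediate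
26 | 3-demethyldigicitrin, 3,5-dihydroxy-2-(3-hydroxy-4,5-dimethoxyphenyl)-6,7,8-trimethoxy-4H-chromen-4-one | COc1cc(-c2oc3c(OC)c(OC)c(OC)c(O)c3c(=O)c2O)cc(O)c1OC | target

**Step count**
Total steps: 12. Longest linear sequence: 9 (steps 1–5 and 9–12).

**Steps most likely to fail**

Step 9. Three processes threaten this step:
- The aryl anion may be protonated before the acyl shift.
- Capture of an aryne hindered on both sides by a weakly nucleophilic carboxylate may be slow.
- The liberated phenoxide may be arylated further, or ring C may close early in an uncontrolled mode.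

The fallback makes the C4a–C4 bond by carbonyl addition, with O1 already in place. It sets out from phenol 7 and dibromoalkene 14 and rejoins the route at 21. Phenol 7 would be formylated at its only free position (MgCl2, Et3N, paraformaldehyde, MeCN, reflux; Casnati–Skattebøl reaction) to 2-hydroxy-3,4,5,6-tetramethoxybenzaldehyde F1. Lithium acetylide 15, made from 14 as in step 8, would be used in slightly more than two equivalents because the first is spent on the phenol. It would add to the aldehyde to give racemic 2-{3-[3-(benzyloxy)-4,5-dimethoxyphenyl]-1-hydroxyprop-2-yn-1-yl}-3,4,5,6-tetramethoxyphenol F2. MnO2 in CH2Cl2 would then oxidise the benzylic propargylic alcohol to 21.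

Step 11. The C3 carbanion may expel the ring oxygen again before boron arrives (β-elimination, the reverse of step 10). Metalation may also stay incomplete in the crowded surroundings of the C4 carbonyl. The fallback replaces carbanion chemistry by electrophilic oxygen transfer. It sets out from 22 and rejoins at 25. Dimethyldioxirane in acetone–CH2Cl2 at 0 °C would epoxidise the C2–C3 double bond to the racemic, cis-fused 1a-[3-(benzyloxy)-4,5-dimethoxyphenyl]-3,4,5,6-tetramethoxy-1a,7a-dihydro-7H-oxireno[2,3-b]chromen-7-one F3. Catalytic p-TsOH in CH2Cl2 would open it at C2, and loss of the C3 proton would give flavonol 25.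

Step 12. Once the first boron phenoxides have formed, they may direct further demethylation at the neighbouring methoxy groups on C6 and C4'. The two cleavages may also need different temperatures, so that one stays incomplete while the other overruns. The fallback separates them into two orthogonal operations. It sets out from 25 and ends at 26. Hydrogenolysis (H2, 10% Pd/C, EtOAc–MeOH, rt) would remove only the benzyl group to give 3-hydroxy-2-(3-hydroxy-4,5-dimethoxyphenyl)-5,6,7,8-tetramethoxy-4H-chromen-4-one F4. Anhydrous AlCl3 in MeCN at 60 °C, followed by dilute HCl to break the aluminium chelate, would then cleave only the carbonyl-chelated 5-methyl ether to give 26.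

**Further compounds**
F1 | step 9 | 2-hydroxy-3,4,5,6-tetramethoxybenzaldehyde | COc1c(O)c(C=O)c(OC)c(OC)c1OC
F2 | step 9 | 2-{3-[3-(benzyloxy)-4,5-dimethoxyphenyl]-1-hydroxyprop-2-yn-1-yl}-3,4,5,6-tetramethoxyphenol (racemic) | COc1c(O)c(C(O)C#Cc2cc(OC)c(OC)c(OCc3ccccc3)c2)c(OC)c(OC)c1OC
F3 | step 11 | 1a-[3-(benzyloxy)-4,5-dimethoxyphenyl]-3,4,5,6-tetramethoxy-1a,7a-dihydro-7H-oxireno[2,3-b]chromen-7-one (cis-fused, racemic, one enantiomer drawn) | COc1cc([C@@]23Oc4c(OC)c(OC)c(OC)c(OC)c4C(=O)[C@@H]2O3)cc(OCc2ccccc2)c1OC
F4 | step 12 | 3-hydroxy-2-(3-hydroxy-4,5-dimethoxyphenyl)-5,6,7,8-tetramethoxy-4H-chromen-4-one | COc1cc(-c2oc3c(OC)c(OC)c(OC)c(OC)c3c(=O)c2O)cc(O)c1OC
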